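## Analysis of the target

- The target is a 3,3,5,5-tetrasubstituted 1,2-dioxolane (ring atoms O1, O2, C3, C4, C5). C3 carries a methyl group and the CH2CO2H arm, C5 a methyl group and an unbranched C16 chain, and C4 is the only ring methylene.
- The chain holds eight methylenes (C1′ to C8′) and then a conjugated 9′E,11′E,13′E triene that ends in an ethyl group.
- The two stereocentres, C3 (R) and C5 (S), are both fully substituted peroxy carbons in a 1,3-relationship. The two methyl groups are trans, so the acetic acid arm is cis to the C5 methyl group.
- At each centre the competing carbon substituents are CH3 and a CH2R group. Substrate-controlled 1,3-induction across C4 is therefore expected to be negligible. This, together with the absolute configuration at two tetrasubstituted C–O carbons, is the real difficulty.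
- The O–O bond excludes hydrogenation, dissolving or low-valent metals, excess hydride, and long contact with phosphines or organometallic reagents. Neither peroxy carbon bears hydrogen, so Kornblum–DeLaMare cleavage is impossible, but the β-peroxy carboxyl unit can open by retro-oxa-Michael elimination under enolising conditions.
- The triene is sensitive to acid, oxidants, radicals and light. It must be made after every acidic and oxidative step, and nothing may be reduced after it.
- The feature the route exploits is C3 itself. Its ring neighbour O2 can stabilise a planar 1,2-dioxolan-3-ylium (peroxycarbenium) ion, so the C3 configuration can be erased and rewritten by an external chiral influence while the exocyclic C3–CH2 bond is formed.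

## Retrosynthetic reasoning

**22 ⇒ 21 ⇒ 18 + 20.** The acid 22 is carried as its methyl ester 21 and unmasked last (acyl C–O cut), because a free acid would interfere with the Lewis-acid and carbanion steps. In 21 the triene is cut at C11′=C12′, which gives enal 18 and allylic phosphonate 20 (one step from bromide 19). This cut is preferred over C13′=C14′ because a pre-formed stabilised phosphonate anion adds to an enal without excess base or phosphine, gives the E geometry by itself, and brings the C13′=C14′ alkene ready-made. The forward reaction must form one E double bond without opening the β-peroxy ester by elimination.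

**18 ⇒ 16 + 17.** Enal 18 is cut at C9′=C10′ by cross-metathesis of the terminal alkene of 16 with 17. This reduces the whole sensitive triene to a monosubstituted alkene that is inert to ylides, silyl cations, Lewis acids and the oxidants used, and that can be present from compound 1 onward. The eight-methylene spacer keeps this handle away from the ring chemistry.

**16 ⇒ 13 + 14 through 15 (key disconnection).** The exocyclic C3–CH2 bond is cut, not a ring bond. O2 stabilises the planar cation 15, which forms from either C3 epimer of peroxyketal 13. C3 therefore need not be carried or relayed; it is created last, at a flat carbon, by face-selective addition of silyl ketene acetal 14 inside a chiral ion pair. The gain is that the one hard stereochemical relationship of the target, C3 against C5 across C4, disappears from the problem: C5 is set alone by reagent control and C3 alone by catalyst control. The forward reaction must generate 15 catalytically, keep the O–O bond intact, and deliver 14 to the face that gives 3R.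

**13 ⇒ 10 ⇒ 9 ⇒ 8 ⇒ 7 ⇒ 6.** The O2–C3 bond of 13 is cut by peroxyketalisation. Acidic alcoholysis of silylperoxy ketone 10 frees hydroperoxy ketone 11, which closes to hemiketal 12 and is trapped as 13; the C3 configuration is irrelevant here. The C3–CH3 bond is cut next (methyl addition to aldehyde 8, then oxidation of carbinol 9). C3 is thus traced to the primary carbinol carbon of 7, the O-silylated form of hydroperoxy alcohol 6. These are functional-group steps only, and they must leave the C5–O1 bond untouched.

**6 ⇒ 5 ⇒ 3 ⇒ 1.** The C5–O1 bond is cut with inversion: perhydrolysis of oxetane 5 at its tertiary carbon. No other disconnection gives a stereospecific entry to a tertiary hydroperoxide with methyl and a plain alkyl chain. The two oxetane methylenes, which become C4 and C3 of the target, are removed by two successive catalytic asymmetric methylene transfers through epoxide 4. This leads to methyl ketone 3, in which only CH3 and CH2R must be told apart by the catalyst, and then to acid 1 through 2.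

## Alternatives that were turned down

**Alternative 1:** the textbook disconnection, the O2–C3 bond by intramolecular oxa-Michael addition.
- Key intermediate: hydroperoxy enoate A1, from ketone 10 by olefination and desilylation.
- Forward key step: with an amine base the C5 hydroperoxide adds 5-exo-trig to the β,β-disubstituted enoate and gives 16 and its C3 epimer A2.
- Turned down because C3 would be formed under the sole influence of C5, whose two carbon substituents are nearly isosteric, so the two envelope transition states are close to degenerate.
- The addition is reversible, and the equilibrium between 16 and A2 is expected to be just as flat.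
- The β,β-disubstituted acceptor is sluggish, and the base it needs invites E/Z scrambling and deconjugation.
- The precursor costs the same C5 chemistry plus an olefination of a methyl ketone, so nothing is saved and about half of the material would end as A2.

**Alternative 2:** two ring bonds at once, C4–C5 and O2–C3, by a (3+2) annulation of a peroxycarbenium ion with an alkene.
- Key intermediate: silylperoxy ketal A3, made from ketone 3.
- Forward key step: a Lewis acid ionises A3 to the acyclic peroxycarbenium ion; alkene A4 attacks through its CH2 terminus; the tertiary cation at C3 is captured by the silylated peroxy oxygen with loss of the silyl group.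
- This is the shortest conceivable route to the constitution of 16 and builds the ring with both quaternary carbons in one step.
- Turned down on stereochemical grounds: the C–C bond forms at an acyclic carbenium carbon flanked by CH3 and CH2R, and the ring closure is the capture of a free tertiary cation.
- Neither the absolute configuration at C5 nor the relative configuration at C3 has a controlling element, so all four stereoisomers would form and resolution plus separation would discard at least three quarters of the material.
- The cation next to CH2CO2Me can also lose a proton instead of closing.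

**Alternative 3:** both C–O bonds, C3–O2 and C5–O1, by stapling the O–O unit onto a chain whose two stereocentres are already present as oxetanes.
- Key intermediate: the C2-symmetric bis-oxetane A5.
- Forward key step: perhydrolysis opens one oxetane intermolecularly, and the new hydroperoxide opens the second by 5-exo-tet attack, each with inversion, giving dioxolane diol A6 stereospecifically.
- Turned down because of what the oxetane carbons leave behind: two 2-hydroxyethyl arms.
- One arm can be oxidised to the acetic acid arm, but the other must be extended by fourteen carbons through an sp3–sp3 bond at C2′ in the presence of the O–O bond.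
- Organometallic reagents attack peroxide oxygen, and an olefination would leave a C2′=C3′ double bond whose reduction neither the triene nor the peroxide would survive.
- The two arms of A6 are homotopic, so the first functionalisation is statistical.
- A5 has no short enantioselective synthesis, because the 1,3-diketone that a double methylene transfer would need is fully enolised.
- The steps before and after the key step would cost more than it wins.

Key step: step 9

Assumption: the sense of induction of the chiral catalysts in steps 2 and 9 is assigned by analogy with the known behaviour of these catalyst classes; both antipodes of each catalyst are available and the one that gives the drawn configuration is meant.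

## Route

Step 1
Reactants: 1 undec-10-enoic acid
Product: 3 dodec-11-en-2-one, via dilithium gem-diolate 2 (not isolated)
Conditions: MeLi (2.2 equiv), THF, 0 °C → rt; then dilute aq HCl, 0 °C
Reagents that add atoms: methyllithium, [Li]C
Why: Addition of MeLi to the lithium carboxylate stops at the dilithium gem-diolate 2, which collapses to the methyl ketone only on aqueous quench (classical methyl ketone synthesis from a carboxylic acid); the terminal alkene is inert.

Step 2
Reactants: 3 dodec-11-en-2-one
Product: 5 (R)-2-(dec-9-en-1-yl)-2-methyloxetane, via epoxide 4 (not isolated)
Conditions: Me2S(O)=CH2 (pre-formed THF solution, 1.2 then 1.5 equiv), LaLi3[(R)-binaphthoxide]3 (5 then 15 mol %), (2,4,6-(MeO)3C6H2)3P=O (5 then 15 mol %), 5 Å MS, THF, rt then 45 °C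
Reagents that add atoms: dimethyloxosulfonium methylide, C[S+](C)(=O)[CH2-]
Why: Catalytic asymmetric Corey–Chaykovsky epoxidation of an alkyl methyl ketone, followed in the same flask by ylide ring expansion of epoxide 4 (attack at the epoxide CH2, then 4-exo-tet closure). The heterobimetallic catalyst sets the quaternary carbon (the future C5) by telling CH3 from the CH2 chain, and the ring expansion does not touch this centre and should further raise the enantiomeric purity because the matched epoxide reacts faster.

Step 3
Reactants: 5 (R)-2-(dec-9-en-1-yl)-2-methyloxetane
Product: 6 (S)-3-hydroperoxy-3-methyltridec-12-en-1-ol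
Conditions: H2O2 (anhydrous, in Et2O, 10 equiv), Me3SiOTf (0.2 equiv), Et2O, −78 → 0 °C
Reagents that add atoms: hydrogen peroxide, OO
Why: Lewis acid-promoted perhydrolysis of a 2,2-disubstituted oxetane: hydrogen peroxide attacks the activated tertiary carbon in an SN2-like opening with inversion, which converts (R)-5 into the (S)-tertiary hydroperoxide and fixes C5 of the target. Low temperature and the ethereal medium disfavour a free tertiary cation.

Step 4
Reactants: 6 (S)-3-hydroperoxy-3-methyltridec-12-en-1-ol
Product: 7 (S)-3-methyl-3-[(triethylsilyl)peroxy]tridec-12-en-1-ol
Conditions: KN(SiMe3)2 (1.0 equiv), THF, −78 °C; then Et3SiCl (1.05 equiv), −78 °C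
Reagents that add atoms: chlorotriethylsilane, CC[Si](Cl)(CC)CC
Why: Chemoselective O-silylation of a hydroperoxide: one equivalent of base deprotonates only the O–O–H group, which is several pKa units more acidic than the alcohol, and the peroxy anion is silylated at −78 °C while the neutral primary alcohol, with no amine catalyst present, stays free.

Step 5
Reactants: 7 (S)-3-methyl-3-[(triethylsilyl)peroxy]tridec-12-en-1-ol
Product: 8 (S)-3-methyl-3-[(triethylsilyl)peroxy]tridec-12-enal
Conditions: Dess–Martin periodinane (1.3 equiv), CH2Cl2, 0 °C → rt
Reagents that add atoms: none
Why: Dess–Martin oxidation under non-basic conditions; the silyl peroxide is not an oxidisable alcohol, and the β-peroxy aldehyde is never exposed to base that could eliminate the peroxide.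

Step 6
Reactants: 8 (S)-3-methyl-3-[(triethylsilyl)peroxy]tridec-12-enal
Product: 9 (4S)-4-methyl-4-[(triethylsilyl)peroxy]tetradec-13-en-2-ol (C2 epimer mixture)
Conditions: MeMgBr (1.2 equiv), THF, −78 °C; aq NH4Cl at −78 °C
Reagents that add atoms: methylmagnesium bromide, C[Mg]Br
Why: Grignard addition to an unhindered aldehyde at −78 °C is much faster than attack of the reagent on the tertiary-alkyl silyl peroxide. The new carbinol centre is of no consequence because it is oxidised in step 7.

Step 7
Reactants: 9 (4S)-4-methyl-4-[(triethylsilyl)peroxy]tetradec-13-en-2-ol
Product: 10 (S)-4-methyl-4-[(triethylsilyl)peroxy]tetradec-13-en-2-one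
Conditions: Dess–Martin periodinane (1.3 equiv), CH2Cl2, 0 °C → rt
Reagents that add atoms: none
Why: Dess–Martin oxidation of the secondary alcohol gives the β-silylperoxy methyl ketone; the quaternary C–O centre cannot epimerise.

Step 8
Reactants: 10 (S)-4-methyl-4-[(triethylsilyl)peroxy]tetradec-13-en-2-one
Product: 13 (5S)-5-(dec-9-en-1-yl)-3-methoxy-3,5-dimethyl-1,2-dioxolane (C3 epimer mixture), via hydroperoxy ketone 11 (not isolated), via hydroxydioxolane 12 (not isolated)
Conditions: p-TsOH·H2O (0.1 equiv), MeOH, 0 °C → rt
Reagents that add atoms: methanol, CO
Why: Acid-catalysed methanolysis of the silyl peroxide frees hydroperoxy ketone 11, which closes to hemiketal 12 by addition of the O–O–H group to the ketone and is trapped as the methyl peroxyketal (known route from silylperoxy ketones to 3-alkoxy-1,2-dioxolanes). The C3 configuration is left uncontrolled on purpose because step 9 erases it.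

Step 9
Reactants: 13 (5S)-5-(dec-9-en-1-yl)-3-methoxy-3,5-dimethyl-1,2-dioxolane (C3 epimer mixture); 14 tert-butyl[(1-methoxyethenyl)oxy]dimethylsilane
Product: 16 methyl 2-[(3R,5S)-5-(dec-9-en-1-yl)-3,5-dimethyl-1,2-dioxolan-3-yl]acetate, via peroxycarbenium ion 15 (not isolated)
Conditions: 14 (1.5 equiv), (S,S)-imidodiphosphorimidate Brønsted acid (two 3,3′-diaryl-(S)-BINOL-derived phosphorus units bridged by NH, each with an N-triflyl group; 5 mol %), toluene, −78 → −60 °C
Reagents that add atoms: none
Why: Proposed new method: the chiral acid is silylated in the flask by 14, and this silyl cation equivalent removes the methoxy group from either C3 epimer of 13, which gives the planar peroxycarbenium ion 15 as an ion pair with the confined chiral imidodiphosphorimidate anion; 14 then adds to C3 and hands its silyl group on, which closes the cycle. The closest known reaction types are the TiCl4- or Me3SiOTf-mediated substitution of 3-alkoxy-1,2-dioxolanes by silyl ketene acetals through the same cation, and the imidodiphosphorimidate-catalysed enantioselective Mukaiyama-type additions of silyl ketene acetals to cyclic oxocarbenium ions and to small aliphatic methyl ketones; the combination of a peroxycarbenium ion with a chiral counteranion has not been shown. No ring is closed: the dioxolane is already present and only the exocyclic C3–CH2 bond is formed. The single new stereocentre C3 is controlled by the catalyst, whose anion shields one face of the flat C3=O2(+) unit, and because both epimers of 13 pass through 15 the step is stereoconvergent. The selectivity needed is facial selectivity at C3 (3R) that does not depend on C5, and the substrate helps by being unbiased: C5 carries CH3 and a CH2 chain of almost the same size, so there is no inherent 1,3-preference for the catalyst to overcome. Chemoselectivity rests on the large nucleophilicity gap between 14 and the monosubstituted alkene, and the low temperature and non-nucleophilic medium are meant to suppress acid-induced O–O heterolysis of 15.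

Step 10
Reactants: 16 methyl 2-[(3R,5S)-5-(dec-9-en-1-yl)-3,5-dimethyl-1,2-dioxolan-3-yl]acetate; 17 (E)-but-2-enal
Product: 18 methyl 2-[(3R,5S)-3,5-dimethyl-5-[(E)-11-oxoundec-9-en-1-yl]-1,2-dioxolan-3-yl]acetate
Conditions: 17 (5 equiv), second-generation Hoveyda–Grubbs catalyst RuCl2(1,3-dimesitylimidazolidin-2-ylidene)(=CH–C6H4-2-OiPr) (5 mol %), CH2Cl2, 40 °C
Reagents that add atoms: none
Why: Cross-metathesis of a terminal alkene with an electron-poor partner under a phosphine-free ruthenium carbene should give the E-enal under thermodynamic control. The di-tert-alkyl peroxide offers neither a C–H next to oxygen nor a coordinating site, and the absence of free phosphine avoids O–O reduction.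

Step 11
Reactants: 19 (E)-1-bromopent-2-ene
Product: 20 diethyl [(E)-pent-2-en-1-yl]phosphonate
Conditions: P(OEt)3 (1.2 equiv), neat, 130 °C, EtBr distilled off
Reagents that add atoms: triethyl phosphite, CCOP(OCC)OCC
Why: Michaelis–Arbuzov reaction at the primary allylic bromide (SN2 at C1), which keeps the E double bond.

Step 12
Reactants: 18 methyl 2-[(3R,5S)-3,5-dimethyl-5-[(E)-11-oxoundec-9-en-1-yl]-1,2-dioxolan-3-yl]acetate; 20 diethyl [(E)-pent-2-en-1-yl]phosphonate
Product: 21 methyl 2-[(3R,5S)-5-[(9E,11E,13E)-hexadeca-9,11,13-trien-1-yl]-3,5-dimethyl-1,2-dioxolan-3-yl]acetate
Conditions: 20 (1.3 equiv), LiN(SiMe3)2 (1.25 equiv), THF, −78 °C; then 18, −78 → 0 °C, exclusion of light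
Reagents that add atoms: none
Why: Horner–Wadsworth–Emmons olefination of an enal with a lithiated allylic phosphonate: reversible addition and elimination through the less crowded oxaphosphetane should favour the new E double bond at C11′=C12′, while the two existing E alkenes are not touched. The anion is pre-formed with a slight deficit of base so that no free amide meets the β-peroxy ester.

Step 13
Reactants: 21 methyl 2-[(3R,5S)-5-[(9E,11E,13E)-hexadeca-9,11,13-trien-1-yl]-3,5-dimethyl-1,2-dioxolan-3-yl]acetate
Product: 22 2-[(3R,5S)-5-[(9E,11E,13E)-hexadeca-9,11,13-trien-1-yl]-3,5-dimethyl-1,2-dioxolan-3-yl]acetic acid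
Conditions: LiOH (3 equiv), THF/MeOH/H2O, 0 °C; then dilute aq HCl to pH 4 at 0 °C, exclusion of light
Reagents that add atoms: lithium hydroxide, [Li+].[OH-]
Why: Saponification of the methyl ester: both peroxy carbons are fully substituted, so base-induced Kornblum–DeLaMare cleavage is impossible, and hydroxide attack at the ester carbonyl at 0 °C should outrun the α-deprotonation that would open the ring by β-elimination. The brief, cold and mild acidification spares the triene.

## Compound list

1 | undec-10-enoic acid | C=CCCCCCCCCC(=O)O | starting material
2 | dilithium dodec-11-ene-2,2-diolate (not isolated) | C=CCCCCCCCCC(C)([O-])[O-].[Li+].[Li+] | intermediate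
3 | dodec-11-en-2-one | C=CCCCCCCCCC(C)=O | intermediate
4 | (R)-2-(dec-9-en-1-yl)-2-methyloxirane (not isolated) | C=CCCCCCCCC[C@]1(C)CO1 | intermediate
5 | (R)-2-(dec-9-en-1-yl)-2-methyloxetane | C=CCCCCCCCC[C@]1(C)CCO1 | intermediate
6 | (S)-3-hydroperoxy-3-methyltridec-12-en-1-ol | C=CCCCCCCCC[C@@](OO)(C)CCO | intermediate
7 | (S)-3-methyl-3-[(triethylsilyl)peroxy]tridec-12-en-1-ol | C=CCCCCCCCC[C@@](OO[Si](CC)(CC)CC)(C)CCO | intermediate
8 | (S)-3-methyl-3-[(triethylsilyl)peroxy]tridec-12-enal | C=CCCCCCCCC[C@@](OO[Si](CC)(CC)CC)(C)CC=O | intermediate
9 | (4S)-4-methyl-4-[(triethylsilyl)peroxy]tetradec-13-en-2-ol (C2 epimer mixture) | C=CCCCCCCCC[C@@](OO[Si](CC)(CC)CC)(C)CC(C)O | intermediate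
10 | (S)-4-methyl-4-[(triethylsilyl)peroxy]tetradec-13-en-2-one | C=CCCCCCCCC[C@@](OO[Si](CC)(CC)CC)(C)CC(C)=O | intermediate
11 | (S)-4-hydroperoxy-4-methyltetradec-13-en-2-one (not isolated) | C=CCCCCCCCC[C@@](OO)(C)CC(C)=O | intermediate
12 | (5S)-5-(dec-9-en-1-yl)-3,5-dimethyl-1,2-dioxolan-3-ol (C3 epimer mixture; not isolated) | C=CCCCCCCCC[C@@]1(C)CC(C)(O)OO1 | intermediate
13 | (5S)-5-(dec-9-en-1-yl)-3-methoxy-3,5-dimethyl-1,2-dioxolane (C3 epimer mixture) | C=CCCCCCCCC[C@@]1(C)CC(C)(OC)OO1 | intermediate
14 | tert-butyl[(1-methoxyethenyl)oxy]dimethylsilane | C=C(OC)O[Si](C)(C)C(C)(C)C | starting material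
15 | (5S)-5-(dec-9-en-1-yl)-3,5-dimethyl-1,2-dioxolan-3-ylium ion (not isolated) | C=CCCCCCCCC[C@@]1(C)CC(C)=[O+]O1 | intermediate
16 | methyl 2-[(3R,5S)-5-(dec-9-en-1-yl)-3,5-dimethyl-1,2-dioxolan-3-yl]acetate | C=CCCCCCCCC[C@@]1(C)C[C@](C)(CC(=O)OC)OO1 | intermediate
17 | (E)-but-2-enal | C/C=C/C=O | starting material
18 | methyl 2-[(3R,5S)-3,5-dimethyl-5-[(E)-11-oxoundec-9-en-1-yl]-1,2-dioxolan-3-yl]acetate | O=C/C=C/CCCCCCCC[C@@]1(C)C[C@](C)(CC(=O)OC)OO1 | intermediate
19 | (E)-1-bromopent-2-ene | CC/C=C/CBr | starting material
20 | diethyl [(E)-pent-2-en-1-yl]phosphonate | CC/C=C/CP(=O)(OCC)OCC | intermediate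
21 | methyl 2-[(3R,5S)-5-[(9E,11E,13E)-hexadeca-9,11,13-trien-1-yl]-3,5-dimethyl-1,2-dioxolan-3-yl]acetate | CC/C=C/C=C/C=C/CCCCCCCC[C@@]1(C)C[C@](C)(CC(=O)OC)OO1 | intermediate
22 | 2-[(3R,5S)-5-[(9E,11E,13E)-hexadeca-9,11,13-trien-1-yl]-3,5-dimethyl-1,2-dioxolan-3-yl]acetic acid (CNP0181055.2) | CC/C=C/C=C/C=C/CCCCCCCC[C@@]1(C)C[C@](C)(CC(=O)O)OO1 | target

## Step count and least certain steps

Total step count: 13. Longest linear sequence: 12 (steps 1 to 10, 12 and 13; step 11 is a one-step side branch).

**Step 9 (key step, proposed new method).**
- What may go wrong: insufficient facial discrimination by the chiral anion, because the ion pair must recognise a small cyclic cation whose two faces differ only through the remote C5 substituents. An unselective background pathway through an achiral silyl cation could also erode the selectivity, and acid-induced O–O heterolysis of 15 with a 1,2-shift is the second threat.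
- Fallback (known chemistry): from 13, stoichiometric TiCl4 and 14 in CH2Cl2 at −78 °C effect the same substitution through 15 without external stereocontrol. This should give 16 together with its C3 epimer, methyl 2-[(3S,5S)-5-(dec-9-en-1-yl)-3,5-dimethyl-1,2-dioxolan-3-yl]acetate F1, with little preference. The two diastereomers are separated by chromatography and the route is rejoined at 16.

**Step 3.**
- What may go wrong: partial ionisation of the activated oxetane to a free tertiary cation, which would leak configuration at C5 and open the way to elimination to a homoallylic alcohol.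
- Fallback: the approach changes from preventing the leak to purging it. Material 6 of lowered enantiomeric purity is carried through steps 4 to 9 unchanged. Because C3 is set by the catalyst in step 9, the minor C5 antipode emerges there not as the enantiomer of 16 but as the diastereomer methyl 2-[(3R,5R)-5-(dec-9-en-1-yl)-3,5-dimethyl-1,2-dioxolan-3-yl]acetate F2, which is removed by chromatography. The fallback sets out from 6 and comes back at 16; it presupposes the catalyst-controlled mode of step 9.

**Step 4.**
- What may go wrong: loss of chemoselectivity through proton exchange between the peroxy anion and the primary alcohol, or silyl transfer from the peroxide oxygen to the neighbouring hydroxyl group. Either process would leave a free hydroperoxide in the oxidation steps.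
- Fallback: from 6, both O–H groups are silylated (Et3SiCl in excess, imidazole, DMF) to give (S)-triethyl({3-methyl-3-[(triethylsilyl)peroxy]tridec-12-en-1-yl}oxy)silane F3. A Swern oxidation, which converts primary triethylsilyl ethers directly into aldehydes, then leads to 8, where the route is rejoined; 7 is bypassed.

**Step 10.**
- What may go wrong: decomposition of the ruthenium carbene by electron transfer to the O–O bond, or stalling of the metathesis by the excess enal, leaving the terminal alkene unconverted.
- Fallback: from 16, ozonolysis (O3, CH2Cl2, −78 °C; then Me2S) gives methyl 2-[(3R,5S)-3,5-dimethyl-5-(9-oxononyl)-1,2-dioxolan-3-yl]acetate F4. A Wittig reaction with (triphenylphosphoranylidene)acetaldehyde in CH2Cl2 at 40 °C then gives 18, where the route is rejoined.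

**Step 12.**
- What may go wrong: incomplete E-selectivity at the new C11′=C12′ bond, γ-attack of the allylic anion, or ring opening of the β-peroxy ester by enolisation and β-elimination if free base is present.
- Fallback: from 19, triphenylphosphine gives [(E)-pent-2-en-1-yl]triphenylphosphonium bromide F5. Its ylide (NaN(SiMe3)2, THF, −78 °C) reacts with 18 to give 21 mixed with its 11′Z isomer, methyl 2-[(3R,5S)-5-[(9E,11Z,13E)-hexadeca-9,11,13-trien-1-yl]-3,5-dimethyl-1,2-dioxolan-3-yl]acetate F6. The mixture is equilibrated to the all-E triene with a catalytic amount of iodine in diffuse light, so geometry is corrected thermodynamically after the olefination; the route is rejoined at 21.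

## Further compounds

F1 | step 9 | methyl 2-[(3S,5S)-5-(dec-9-en-1-yl)-3,5-dimethyl-1,2-dioxolan-3-yl]acetate | C=CCCCCCCCC[C@@]1(C)C[C@@](C)(CC(=O)OC)OO1
F2 | step 3 | methyl 2-[(3R,5R)-5-(dec-9-en-1-yl)-3,5-dimethyl-1,2-dioxolan-3-yl]acetate | C=CCCCCCCCC[C@]1(C)C[C@](C)(CC(=O)OC)OO1
F3 | step 4 | (S)-triethyl({3-methyl-3-[(triethylsilyl)peroxy]tridec-12-en-1-yl}oxy)silane | C=CCCCCCCCC[C@@](OO[Si](CC)(CC)CC)(C)CCO[Si](CC)(CC)CC
F4 | step 10 | methyl 2-[(3R,5S)-3,5-dimethyl-5-(9-oxononyl)-1,2-dioxolan-3-yl]acetate | O=CCCCCCCCC[C@@]1(C)C[C@](C)(CC(=O)OC)OO1
F5 | step 12 | [(E)-pent-2-en-1-yl]triphenylphosphonium bromide | CC/C=C/C[P+](c1ccccc1)(c1ccccc1)c1ccccc1.[Br-]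
F6 | step 12 | methyl 2-[(3R,5S)-5-[(9E,11Z,13E)-hexadeca-9,11,13-trien-1-yl]-3,5-dimethyl-1,2-dioxolan-3-yl]acetate | CC/C=C/C=C\C=C\CCCCCCCC[C@@]1(C)C[C@](C)(CC(=O)OC)OO1
A1 | alternative 1 | methyl (2E,5S)-5-hydroperoxy-3,5-dimethylpentadeca-2,14-dienoate | C=CCCCCCCCC[C@@](OO)(C)C/C(C)=C/C(=O)OC
A2 | alternative 1 | methyl 2-[(3S,5S)-5-(dec-9-en-1-yl)-3,5-dimethyl-1,2-dioxolan-3-yl]acetate | C=CCCCCCCCC[C@@]1(C)C[C@@](C)(CC(=O)OC)OO1
A3 | alternative 2 | triethyl[(2-methoxydodec-11-en-2-yl)peroxy]silane (racemic) | C=CCCCCCCCCC(C)(OC)OO[Si](CC)(CC)CC
A4 | alternative 2 | methyl 3-methylbut-3-enoate | C=C(C)CC(=O)OC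
A5 | alternative 3 | (2R,2′R)-2,2′-methylenebis(2-methyloxetane) | O1CC[C@]1(C)C[C@@]2(C)CCO2
A6 | alternative 3 | 2,2′-[(3S,5S)-3,5-dimethyl-1,2-dioxolane-3,5-diyl]di(ethan-1-ol) | OCC[C@@]1(C)C[C@](C)(CCO)OO1
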